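**Plan**

- Retrosynthetic cuts: the lactone C15–O16 bond and C13–C14 (acetate unit onto a cyclic peroxycarbenium ion), C13–O (hemiperketal), C9–O (H2O2 opening of an 8α,9α-epoxide) and C8=C17 (dehydration), then C12–C13 and C9–C11 (two Pd couplings from a C9 enol triflate), and last ring A across C4–C5 and C1–C10.
- Enabling feature: ring B carries oxygen at C6 and C9 in a 1,4-relationship, with C9 flanked by the methyl-bearing carbons C10 (C20) and C8 (C17), so it maps onto 2,6-dimethyl-1,4-benzoquinone. C1–C4 of ring A, with oxygen at C2, maps onto a 2-silyloxy-1,3-diene whose (Z)-terminus C4 already holds C18 and C19.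
- Forward order: butenolide to (Z)-diene; Diels–Alder union with the quinone (ring B preformed, ring A closed); ring B edited to the 8(9)-ene bearing the C11–C13 chain; 1,2-dioxane closed through O–O–C13; lactone ring last.
- Stereochemistry: C4 and C10 from the catalyst-controlled endo cycloaddition of the (Z)-diene; C5 by equilibration to the trans-decalin; C2 and C6 by thermodynamic ketone reduction; C9 by α-epoxidation followed by backside opening with H2O2; C13 by axial attack on the dioxanyl cation.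

Key step: step 5

Locants follow labdane numbering of the target (ring A C1–C5/C10, ring B C5–C10, C11–C12 tether, C13 spiro carbon, C14/C15/C16 lactone, C17 on C8, C18 = 4α-CH3, C19 = 4β-CH2O, C20 = 10β-CH3); α is the face opposite C20.

Assumption: the (R)-oxazaborolidinium catalyst is taken to expose the quinone face that leads to adduct 8 as drawn; if the facial sense is the opposite one, the (S)-catalyst is used with no other change.

**Route**

Step 1
Reactants: 1 4-methylfuran-2(5H)-one
Product: 2 (Z)-4-hydroxy-N-methoxy-N,3-dimethylbut-2-enamide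
Conditions: MeNH(OMe)·HCl, i-PrMgCl, THF, −20 °C
Reagents that add atoms: N,O-dimethylhydroxylamine hydrochloride, CNOC.Cl
Why: Aminolysis of the lactone by the chloromagnesium amide (Weinreb amide formation) opens the ring, so the cis relation of C2 and C19 across C3=C4 is inherited from the butenolide.

Step 2
Reactants: 2 (Z)-4-hydroxy-N-methoxy-N,3-dimethylbut-2-enamide
Product: 3 (Z)-4-(tert-butyldimethylsilyloxy)-N-methoxy-N,3-dimethylbut-2-enamide
Conditions: TBSCl, imidazole, DMF, 0 °C → rt
Reagents that add atoms: tert-butyldimethylsilyl chloride, CC(C)(C)[Si](C)(C)Cl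
Why: Silylation of the primary allylic alcohol blocks relactonization and installs the C19 protecting group.

Step 3
Reactants: 3 (Z)-4-(tert-butyldimethylsilyloxy)-N-methoxy-N,3-dimethylbut-2-enamide
Product: 4 (Z)-5-(tert-butyldimethylsilyloxy)-4-methylpent-3-en-2-one
Conditions: MeMgBr, THF, 0 °C
Reagents that add atoms: methylmagnesium bromide, C[Mg]Br
Why: Weinreb ketone synthesis, in which the chelated tetrahedral intermediate prevents over-addition and the (Z)-alkene is untouched.

Step 4
Reactants: 4 (Z)-5-(tert-butyldimethylsilyloxy)-4-methylpent-3-en-2-one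
Product: 6 (Z)-2,5-bis(tert-butyldimethylsilyloxy)-4-methylpenta-1,3-diene, via lithium dienolate 5 (not isolated)
Conditions: LiN(i-Pr)2, THF, −78 °C; then TBSOTf, −78 °C
Reagents that add atoms: tert-butyldimethylsilyl trifluoromethanesulfonate, CC(C)(C)[Si](C)(C)OS(=O)(=O)C(F)(F)F
Why: Kinetic deprotonation of the methyl ketone at the α′-methyl and O-silylation of the cross-conjugated enolate should give the 2-silyloxy diene without isomerizing the (Z)-alkene.

Step 5
Reactants: 6 (Z)-2,5-bis(tert-butyldimethylsilyloxy)-4-methylpenta-1,3-diene + 7 2,6-dimethyl-1,4-benzoquinone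
Product: 8 cis-fused cycloadduct (2-OTBS-2(3)-ene; 19-OTBS; 6,9-dioxo-7(8)-ene; 8-CH3; 4α-CH3; 4β-CH2OTBS; 5β-H; 10β-CH3)
Conditions: (R)-B-(o-tolyl)oxazaborolidine from (R)-α,α-diphenylprolinol (20 mol %), Tf2NH (20 mol %), CH2Cl2, −78 → −40 °C
Reagents that add atoms: none
Why: The triflimide-activated oxazaborolidinium ion binds the quinone at the C6 carbonyl (the one flanked by two C–H), which lowers the LUMO at the methyl-bearing β-carbon C10, and the diene adds in a concerted but strongly asynchronous endo [4+2] in which the CH2 terminus C1 bonds to C10 first and the fully substituted terminus C4 then closes ring A onto C5. The closest known reaction type is the chiral oxazaborolidinium-catalysed Diels–Alder reaction of 2-silyloxy dienes with substituted 1,4-benzoquinones. Ring A closes in the cycloaddition mode (six-membered, suprafacial on both partners; at the stepwise limit a Mukaiyama–Michael addition followed by closure of the quinone enolate carbon C5 onto the silyloxyallyl cation terminus C4). C10 and C5 form cis by suprafacial addition to the quinone C=C, with the absolute sense set by the catalyst shielding one face of the bound quinone, and C4 is set relative to them by the (Z)-geometry of the diene in the endo transition state, which places the inside CH2OTBS cis to the C10 methyl. The step needs regioselectivity (C1 to C–CH3, C4 to C–H), endo selectivity and face selectivity, which should be secured by catalyst coordination at the less hindered C6=O, by the larger HOMO coefficient at C1 of the 2-silyloxy-4,4-dialkyl diene, and by sterics that keep the disubstituted terminus away from the methyl-bearing carbon.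

Step 6
Reactants: 8 cis-fused cycloadduct
Product: 9 trans-fused ene-dione (as 8 but 5α-H)
Conditions: DBU, PhMe, 50 °C
Reagents that add atoms: none
Why: Reversible enolization of the C6 ketone toward C5 (its only α-hydrogen in the ene-dione) should equilibrate the ring fusion to the trans-decalin, the classical course for angular-methyl quinone adducts, with reprotonation on the α-face away from the β-CH2OTBS and β-CH3 groups.

Step 7
Reactants: 9 trans-fused ene-dione
Product: 11 9-triflyloxy-8(9)-ene 6-ketone (2-OTBS-2(3)-ene; 19-OTBS), via potassium enolate 10 (not isolated)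
Conditions: K[(s-Bu)3BH] (K-Selectride, 1.05 equiv), THF, −78 °C; then PhNTf2, −78 → 0 °C
Reagents that add atoms: N-phenylbis(trifluoromethanesulfonimide), O=S(=O)(N(c1ccccc1)S(=O)(=O)C(F)(F)F)C(F)(F)F
Why: Conjugate hydride delivery to the unsubstituted carbon C7 of the ene-dione generates the C9 enolate regiospecifically, and O-triflation fixes the 8(9)-double bond and activates C9 for coupling.

Step 8
Reactants: 11 9-triflyloxy-8(9)-ene 6-ketone
Product: 12 9-vinyl-8(9)-ene 6-ketone (2-OTBS-2(3)-ene; 19-OTBS)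
Conditions: Bu3SnCH=CH2, Pd(PPh3)4 (5 mol %), LiCl, THF, 65 °C
Reagents that add atoms: tributyl(vinyl)stannane, C=C[Sn](CCCC)(CCCC)CCCC
Why: Stille coupling of the hindered enol triflate installs C11 and C12 under neutral conditions that leave the ketone and the silyl enol ether alone.

Step 9
Reactants: 12 9-vinyl-8(9)-ene 6-ketone
Product: 13 2,6-diketone (19-OTBS; 8(9)-ene; 9-vinyl; 5α-H)
Conditions: Bu4NF, AcOH, THF, 0 °C
Reagents that add atoms: none
Why: Buffered fluoride cleaves the silyl enol ether far faster than the neopentyl TBS ether and avoids base-induced migration of the β,γ-double bond.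

Step 10
Reactants: 13 2,6-diketone
Product: 14 2α,6α-diol (19-OTBS; 8(9)-ene; 9-vinyl)
Conditions: SmI2, THF/H2O, 0 °C → rt
Reagents that add atoms: none
Why: Single-electron reduction of both ketones with water as proton source should give the thermodynamically preferred equatorial 2α- and 6α-alcohols through configurationally labile ketyl and organosamarium intermediates, where hydride reagents would attack the open α-face and give the axial β-alcohols.

Step 11
Reactants: 14 2α,6α-diol
Product: 15 2α,6α,19-tris(TBS) ether (8(9)-ene; 9-vinyl)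
Conditions: TBSOTf, 2,6-lutidine, CH2Cl2, 0 °C
Reagents that add atoms: tert-butyldimethylsilyl trifluoromethanesulfonate, CC(C)(C)[Si](C)(C)OS(=O)(=O)C(F)(F)F
Why: Silyl triflate protection of the two secondary alcohols gives one protecting-group type for a single late deprotection.

Step 12
Reactants: 16 2-bromoprop-2-en-1-ol
Product: 17 (2-bromoallyloxy)(tert-butyl)dimethylsilane
Conditions: TBSCl, imidazole, CH2Cl2, rt
Reagents that add atoms: tert-butyldimethylsilyl chloride, CC(C)(C)[Si](C)(C)Cl
Why: Routine silylation gives the vinyl bromide that will supply C13 and C16.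

Step 13
Reactants: 15 2α,6α,19-tris(TBS) ether + 17 (2-bromoallyloxy)(tert-butyl)dimethylsilane
Product: 19 8(9)-ene with the side chain CH2CH2C(=CH2)CH2OTBS on C9, via alkylborane 18 (not isolated)
Conditions: 9-BBN, THF, rt; then 17, Pd(dppf)Cl2 (5 mol %), AsPh3, K3PO4 (aq), DMF, rt
Reagents that add atoms: none
Why: Anti-Markovnikov hydroboration of the only monosubstituted alkene followed by B-alkyl Suzuki–Miyaura coupling with the vinyl bromide builds the C12–C13 bond and leaves C13 as a masked ketone.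

Step 14
Reactants: 19 8(9)-ene with the 2-(silyloxymethyl)allyl side chain
Product: 20 8α,9α-epoxide
Conditions: mCPBA (1.05 equiv), NaHCO3, CH2Cl2, −20 → 0 °C
Reagents that add atoms: 3-chloroperoxybenzoic acid, OOC(=O)c1cccc(Cl)c1
Why: Peracid epoxidation is fastest at the electron-rich tetrasubstituted 8(9)-alkene and should occur from the α-face, opposite the axial C20 methyl and C19 CH2OTBS groups.

Step 15
Reactants: 20 8α,9α-epoxide
Product: 21 9β-hydroperoxy-8α-ol (8β-CH3; C11 now α)
Conditions: H2O2 (anhydrous, in Et2O), H3PMo12O40 (5 mol %), Et2O, 0 °C → rt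
Reagents that add atoms: hydrogen peroxide, OO
Why: In this acid-catalysed perhydrolysis the C9–O bond (tertiary, next to quaternary C10) should ionize preferentially, as in the acid chemistry of 8α,9α-epoxy labdanes, and H2O2 enters from the β-face anti to the departing oxygen, so C9 is set by inversion while C8 keeps its α-oxygen.

Step 16
Reactants: 21 9β-hydroperoxy-8α-ol
Product: 22 9β-(triethylsilylperoxy)-8α-ol
Conditions: Et3SiCl, imidazole, CH2Cl2, 0 °C
Reagents that add atoms: chlorotriethylsilane, CC[Si](Cl)(CC)CC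
Why: The acidic, unhindered hydroperoxide is silylated selectively over the tertiary alcohol, which masks it for the next two steps.

Step 17
Reactants: 22 9β-(triethylsilylperoxy)-8α-ol
Product: 24 C13 ketone (side chain CH2CH2C(=O)CH2OTBS), via methoxy hydroperoxide 23 (not isolated)
Conditions: O3, CH2Cl2/MeOH, −78 °C; then Me2S, −78 °C → rt
Reagents that add atoms: ozone, [O-][O+]=O; methanol, CO (retained only in 23)
Why: Ozonolysis of the one remaining alkene (carbonyl oxide trapped by methanol), then reduction of the α-methoxy hydroperoxide by Me2S, unmasks the C13 ketone, and the silyl peroxide is inert to the sulfide.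

Step 18
Reactants: 24 C13 ketone with 8α-OH
Product: 25 8(17)-ene (9β-OOSiEt3; C13 ketone)
Conditions: SOCl2, pyridine, CH2Cl2, −78 → −30 °C
Reagents that add atoms: none
Why: In the E2 elimination of the chlorosulfite the equatorial 8α-leaving group has no antiperiplanar ring hydrogen and C9 has no hydrogen at all, so loss should occur toward the C17 methyl to give the exocyclic alkene, as with 8α-hydroxy labdanes and drimanes.

Step 19
Reactants: 25 8(17)-ene with 9β-OOSiEt3 and C13 ketone
Product: 27 cyclic hemiperketal (9β,13-epidioxy-13-ol; both C13 epimers), via hydroperoxy ketone 26 (not isolated)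
Conditions: Bu4NF, AcOH, THF, 0 °C
Reagents that add atoms: none
Why: Fluoride cleaves the labile Si–OO bond selectively and the freed hydroperoxide adds to the C13 ketone to close the six-membered 1,2-dioxan-3-ol.

Step 20
Reactants: 27 cyclic hemiperketal
Product: 28 methyl ester (9β,13-epidioxy; C13 bearing CH2CO2CH3 and CH2OTBS; 13S)
Conditions: CH2=C(OMe)OTBS (3 equiv), TMSOTf (20 mol %), CH2Cl2, −78 °C
Reagents that add atoms: 1-(tert-butyldimethylsilyloxy)-1-methoxyethene, C=C(OC)O[Si](C)(C)C(C)(C)C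
Why: Lewis-acid ionization of the anomeric C13–O bond gives a 1,2-dioxan-3-ylium (peroxycarbenium) ion that the silyl ketene acetal attacks axially (Mukaiyama-type alkylation of a cyclic peroxyketal), and because the quaternary C10 of the spiro centre sits pseudo-equatorial in the half-chair, the acetate arm should end up cis to C10 as in the target.

Step 21
Reactants: 28 methyl ester
Product: 30 target, 2α,6α,19-trihydroxy-9β,13-epidioxylabd-8(17)-en-15,16-olide (CNP0262224.1), via hydroxy ester 29 (not isolated)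
Conditions: HF·pyridine, pyridine, THF, 0 °C → rt
Reagents that add atoms: none
Why: Fluoride removes the four TBS ethers and the freed C16 alcohol should lactonize onto the methyl ester (five-membered ring, helped by the quaternary C13), while the di-tertiary peroxide tolerates the buffered acid.

**Compound list**

1 | 4-methylfuran-2(5H)-one | CC1=CC(=O)OC1 | starting material
2 | (Z)-4-hydroxy-N-methoxy-N,3-dimethylbut-2-enamide | CON(C)C(=O)/C=C(C)\CO | intermediate
3 | (Z)-4-(tert-butyldimethylsilyloxy)-N-methoxy-N,3-dimethylbut-2-enamide | CON(C)C(=O)/C=C(C)\CO[Si](C)(C)C(C)(C)C | intermediate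
4 | (Z)-5-(tert-butyldimethylsilyloxy)-4-methylpent-3-en-2-one | CC(=O)/C=C(C)\CO[Si](C)(C)C(C)(C)C | intermediate
5 | lithium dienolate of 4 | [Li+].C=C([O-])/C=C(C)\CO[Si](C)(C)C(C)(C)C | intermediate
6 | (Z)-2,5-bis(tert-butyldimethylsilyloxy)-4-methylpenta-1,3-diene | C=C(O[Si](C)(C)C(C)(C)C)/C=C(C)\CO[Si](C)(C)C(C)(C)C | intermediate
7 | 2,6-dimethyl-1,4-benzoquinone | CC1=CC(=O)C=C(C)C1=O | starting material
8 | cis-fused cycloadduct (5β-H) | CC1=CC(=O)[C@@H]2[C@@](C)(CO[Si](C)(C)C(C)(C)C)C=C(O[Si](C)(C)C(C)(C)C)C[C@]2(C)C1=O | intermediate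
9 | trans-fused ene-dione (5α-H) | CC1=CC(=O)[C@H]2[C@@](C)(CO[Si](C)(C)C(C)(C)C)C=C(O[Si](C)(C)C(C)(C)C)C[C@]2(C)C1=O | intermediate
10 | potassium 8(9)-en-9-olate | CC=1CC(=O)[C@H]2[C@@](C)(CO[Si](C)(C)C(C)(C)C)C=C(O[Si](C)(C)C(C)(C)C)C[C@]2(C)C=1[O-].[K+] | intermediate
11 | 9-triflyloxy-8(9)-ene 6-ketone | CC=1CC(=O)[C@H]2[C@@](C)(CO[Si](C)(C)C(C)(C)C)C=C(O[Si](C)(C)C(C)(C)C)C[C@]2(C)C=1OS(=O)(=O)C(F)(F)F | intermediate
12 | 9-vinyl-8(9)-ene 6-ketone | CC=1CC(=O)[C@H]2[C@@](C)(CO[Si](C)(C)C(C)(C)C)C=C(O[Si](C)(C)C(C)(C)C)C[C@]2(C)C=1C=C | intermediate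
13 | 2,6-diketone | CC=1CC(=O)[C@H]2[C@@](C)(CO[Si](C)(C)C(C)(C)C)CC(=O)C[C@]2(C)C=1C=C | intermediate
14 | 2α,6α-diol | CC=1C[C@H](O)[C@H]2[C@@](C)(CO[Si](C)(C)C(C)(C)C)C[C@H](O)C[C@]2(C)C=1C=C | intermediate
15 | 2α,6α,19-tris(TBS) ether | CC=1C[C@H](O[Si](C)(C)C(C)(C)C)[C@H]2[C@@](C)(CO[Si](C)(C)C(C)(C)C)C[C@H](O[Si](C)(C)C(C)(C)C)C[C@]2(C)C=1C=C | intermediate
16 | 2-bromoprop-2-en-1-ol | C=C(Br)CO | starting material
17 | (2-bromoallyloxy)(tert-butyl)dimethylsilane | C=C(Br)CO[Si](C)(C)C(C)(C)C | intermediate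
18 | B-alkyl-9-BBN (boron on C12) | CC=1C[C@H](O[Si](C)(C)C(C)(C)C)[C@H]2[C@@](C)(CO[Si](C)(C)C(C)(C)C)C[C@H](O[Si](C)(C)C(C)(C)C)C[C@]2(C)C=1CCB1C2CCCC1CCC2 | intermediate
19 | 8(9)-ene with CH2CH2C(=CH2)CH2OTBS on C9 | CC=1C[C@H](O[Si](C)(C)C(C)(C)C)[C@H]2[C@@](C)(CO[Si](C)(C)C(C)(C)C)C[C@H](O[Si](C)(C)C(C)(C)C)C[C@]2(C)C=1CCC(=C)CO[Si](C)(C)C(C)(C)C | intermediate
20 | 8α,9α-epoxide | C[C@@]13C[C@H](O[Si](C)(C)C(C)(C)C)[C@H]2[C@@](C)(CO[Si](C)(C)C(C)(C)C)C[C@H](O[Si](C)(C)C(C)(C)C)C[C@]2(C)[C@]1(CCC(=C)CO[Si](C)(C)C(C)(C)C)O3 | intermediate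
21 | 9β-hydroperoxy-8α-ol | C[C@@]1(O)C[C@H](O[Si](C)(C)C(C)(C)C)[C@H]2[C@@](C)(CO[Si](C)(C)C(C)(C)C)C[C@H](O[Si](C)(C)C(C)(C)C)C[C@]2(C)[C@]1(OO)CCC(=C)CO[Si](C)(C)C(C)(C)C | intermediate
22 | 9β-(triethylsilylperoxy)-8α-ol | C[C@@]1(O)C[C@H](O[Si](C)(C)C(C)(C)C)[C@H]2[C@@](C)(CO[Si](C)(C)C(C)(C)C)C[C@H](O[Si](C)(C)C(C)(C)C)C[C@]2(C)[C@]1(OO[Si](CC)(CC)CC)CCC(=C)CO[Si](C)(C)C(C)(C)C | intermediate
23 | C13 α-methoxy hydroperoxide | C[C@@]1(O)C[C@H](O[Si](C)(C)C(C)(C)C)[C@H]2[C@@](C)(CO[Si](C)(C)C(C)(C)C)C[C@H](O[Si](C)(C)C(C)(C)C)C[C@]2(C)[C@]1(OO[Si](CC)(CC)CC)CCC(OC)(OO)CO[Si](C)(C)C(C)(C)C | intermediate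
24 | C13 ketone (8α-OH; 9β-OOSiEt3) | C[C@@]1(O)C[C@H](O[Si](C)(C)C(C)(C)C)[C@H]2[C@@](C)(CO[Si](C)(C)C(C)(C)C)C[C@H](O[Si](C)(C)C(C)(C)C)C[C@]2(C)[C@]1(OO[Si](CC)(CC)CC)CCC(=O)CO[Si](C)(C)C(C)(C)C | intermediate
25 | 8(17)-ene C13 ketone (9β-OOSiEt3) | C=C1C[C@H](O[Si](C)(C)C(C)(C)C)[C@H]2[C@@](C)(CO[Si](C)(C)C(C)(C)C)C[C@H](O[Si](C)(C)C(C)(C)C)C[C@]2(C)[C@]1(OO[Si](CC)(CC)CC)CCC(=O)CO[Si](C)(C)C(C)(C)C | intermediate
26 | 9β-hydroperoxy C13 ketone | C=C1C[C@H](O[Si](C)(C)C(C)(C)C)[C@H]2[C@@](C)(CO[Si](C)(C)C(C)(C)C)C[C@H](O[Si](C)(C)C(C)(C)C)C[C@]2(C)[C@]1(OO)CCC(=O)CO[Si](C)(C)C(C)(C)C | intermediate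
27 | cyclic hemiperketal (9β,13-epidioxy-13-ol; both C13 epimers) | C=C1C[C@H](O[Si](C)(C)C(C)(C)C)[C@H]2[C@@](C)(CO[Si](C)(C)C(C)(C)C)C[C@H](O[Si](C)(C)C(C)(C)C)C[C@]2(C)[C@]12CCC(O)(CO[Si](C)(C)C(C)(C)C)OO2 | intermediate
28 | methyl ester (13S; 9β,13-epidioxy) | C=C1C[C@H](O[Si](C)(C)C(C)(C)C)[C@H]2[C@@](C)(CO[Si](C)(C)C(C)(C)C)C[C@H](O[Si](C)(C)C(C)(C)C)C[C@]2(C)[C@]12CC[C@](CC(=O)OC)(CO[Si](C)(C)C(C)(C)C)OO2 | intermediate
29 | tetraol hydroxy ester | C=C1C[C@H](O)[C@H]2[C@@](C)(CO)C[C@H](O)C[C@]2(C)[C@]12CC[C@](CC(=O)OC)(CO)OO2 | intermediate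
30 | 2α,6α,19-trihydroxy-9β,13-epidioxylabd-8(17)-en-15,16-olide (CNP0262224.1) | C=C1C[C@H](O)[C@H]2[C@@](C)(CO)C[C@H](O)C[C@]2(C)[C@]12CC[C@]1(COC(=O)C1)OO2 | target

**Totals and risks**

Total step count: 21. Longest linear sequence: 20 steps (steps 1–11 and 13–21).

The three steps most likely to fail:

1. Step 5. The hindered (Z)-disubstituted diene terminus may be slow to reach the s-cis geometry, so the catalyst could promote only conjugate addition, desilylation or oligomerization of the diene, or regio- and facial control could erode. The fallback makes the two bonds in separate events. It sets out from 6 and 7: the same Lewis acid at −78 °C followed by aqueous quench is used only for the Mukaiyama–Michael addition to the methyl-bearing quinone carbon, giving 2,6-dimethyl-2-[(Z)-5-(tert-butyldimethylsilyloxy)-4-methyl-2-oxopent-3-enyl]cyclohex-5-ene-1,4-dione F1. Ring A is then closed by intramolecular Michael addition of the C5 enolate onto C4 of the (Z)-enone (KN(SiMe3)2, THF, −78 → 0 °C), and the resulting C2 enolate is trapped with TBSCl. The route is rejoined at 8, and any mixture at C5 is levelled in step 6.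

2. Step 15. After ionization of the C9–O bond, loss of H11 to an allylic alcohol, a 1,2-shift of the C20 methyl, or attack at C8 could outrun capture by H2O2 at C9. The fallback delivers the peroxide from a tether and sets out from 20. Ozonolysis of the side-chain alkene in CH2Cl2/MeOH gives the epoxy α-methoxy hydroperoxide F2. Catalytic camphorsulfonic acid then induces 6-exo opening of the epoxide at C9 with inversion, and the liberated 8α-oxygen displaces methanol to give the bridged peroxy ketal (9β,13-epidioxy-8α,13-epoxide) F3. 1-Methoxy-1-(trimethylsilyloxy)ethene with TMSOTf opens the C13–O8 bond with entry of the acetate unit anti to the leaving oxygen, giving the 8α-hydroxy ester F4. Dehydration with SOCl2/pyridine as in step 18 rejoins the route at 28.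

3. Step 20. The Lewis acid may activate the O–O bond (Criegee-type fragmentation) or the allylic C9–O bond in place of the anomeric C13–O bond, and facial bias at C13 may be insufficient. The fallback replaces cation chemistry by an anionic ring closure and sets out from 25. Horner–Wadsworth–Emmons olefination of the C13 ketone ((MeO)2P(O)CH2CO2Me, NaH, THF) gives the α,β-unsaturated ester F5 (alkene isomers). Bu4NF then cleaves the silyl peroxide, and the peroxide anion closes the 1,2-dioxane by 6-exo conjugate addition to C13 under equilibrating conditions. The route is rejoined at 28.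

Further compounds
F1 | step 5 | 2,6-dimethyl-2-[(Z)-5-(tert-butyldimethylsilyloxy)-4-methyl-2-oxopent-3-enyl]cyclohex-5-ene-1,4-dione | CC1=CC(=O)C[C@](C)(CC(=O)/C=C(C)\CO[Si](C)(C)C(C)(C)C)C1=O
F2 | step 15 | 8α,9α-epoxide with C13 as C(OMe)(OOH) | C[C@@]13C[C@H](O[Si](C)(C)C(C)(C)C)[C@H]2[C@@](C)(CO[Si](C)(C)C(C)(C)C)C[C@H](O[Si](C)(C)C(C)(C)C)C[C@]2(C)[C@]1(CCC(OC)(OO)CO[Si](C)(C)C(C)(C)C)O3
F3 | step 15 | bridged peroxy ketal (9β,13-epidioxy-8α,13-epoxide) | C[C@@]1(O3)C[C@H](O[Si](C)(C)C(C)(C)C)[C@H]2[C@@](C)(CO[Si](C)(C)C(C)(C)C)C[C@H](O[Si](C)(C)C(C)(C)C)C[C@]2(C)[C@]14CC[C@@]3(CO[Si](C)(C)C(C)(C)C)OO4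
F4 | step 15 | 8α-hydroxy analogue of 28 (8β-CH3) | C[C@@]1(O)C[C@H](O[Si](C)(C)C(C)(C)C)[C@H]2[C@@](C)(CO[Si](C)(C)C(C)(C)C)C[C@H](O[Si](C)(C)C(C)(C)C)C[C@]2(C)[C@]12CC[C@](CC(=O)OC)(CO[Si](C)(C)C(C)(C)C)OO2
F5 | step 20 | α,β-unsaturated methyl ester at C13=C14 (9β-OOSiEt3; 8(17)-ene) | C=C1C[C@H](O[Si](C)(C)C(C)(C)C)[C@H]2[C@@](C)(CO[Si](C)(C)C(C)(C)C)C[C@H](O[Si](C)(C)C(C)(C)C)C[C@]2(C)[C@]1(OO[Si](CC)(CC)CC)CCC(=CC(=O)OC)CO[Si](C)(C)C(C)(C)C
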